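**Retrosynthetic overview**
1. Tetrahydrofuran ring, formed last: O1–C7a by 5-exo oxa-Michael addition of the C2 alkoxide to the unsubstituted enone arm of a 4,4-disubstituted 2-methoxycyclohexa-2,5-dienone (megaphone-type 8.1′ neolignan closing 7.O.6′).
2. C3–C3a (8–1′) bond: para attack of (E)-methylisoeugenol on the phenoxonium ion of eugenol inside a chiral ion pair. The benzylic cation takes up acetate, whose oxygen becomes O1.
3. The six-membered ring is the dearomatised ring of eugenol; no carbocycle is built. Ring order: cyclohexadienone (dearomatisation), then tetrahydrofuran.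
4. Stereocentres: C3a and C3 in the C–C coupling (chiral counter-anion), C2 in the cation capture (Felkin-type), C7a in the ring closure (cis fusion).

Assumption: the sense of induction of the chiral acid in step 2 cannot be predicted from first principles; whichever catalyst enantiomer delivers the drawn product is used.

**Step 1**
Reactants: 1 eugenol (4-allyl-2-methoxyphenol)
Product: 2 rac-6-acetoxy-4-allyl-6-methoxycyclohexa-2,4-dien-1-one (o-quinol acetate)
Conditions: PhI(OAc)2 (1.05 equiv), CH2Cl2, −78 to −30 °C; filtered cold, used at once
Reagents that add atoms: (diacetoxyiodo)benzene, CC(=O)OI(OC(C)=O)c1ccccc1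
Why: Wessely-type oxidative acetoxylation (phenol dearomatisation by a trivalent-iodine diacetate) places acetate on the methoxy-bearing carbon of a 2-methoxyphenol; the new stereocentre is racemic and irrelevant because it is erased on ionisation in step 2, and the allyl group survives the cold, non-nucleophilic medium.

**Step 2**
Reactants: 2 rac-6-acetoxy-4-allyl-6-methoxycyclohexa-2,4-dien-1-one; 3 (E)-methylisoeugenol [(E)-1,2-dimethoxy-4-(prop-1-en-1-yl)benzene]
Product: 6 (1S,2R)-1-(3,4-dimethoxyphenyl)-2-[(1R)-3-methoxy-4-oxo-1-(prop-2-en-1-yl)cyclohexa-2,5-dien-1-yl]propyl acetate, via phenoxonium ion 4 (not isolated), via benzylic cation 5 (not isolated)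
Conditions: 3 (1.5 equiv), IDPi acid (5 mol %, the enantiomer that gives 6; imidodiphosphorimidate Brønsted acid from two 3,3′-diaryl-BINOL units, N-triflyl), CH2Cl2/toluene 1:1, −60 °C
Reagents that add atoms: none
Why: Proposed new method: the strong, confined chiral acid ionises 2 (loss of acetic acid) to the contact ion pair of 4, whose allyl-bearing carbon (para to the carbonyl oxygen, SN1′-type allylic transposition) is attacked by the β-carbon of 3 on the face left open by the anion with the aryl group stacked over the hydrogen-bearing arm (setting C3a and C3 together), and cation 5 is then captured by the acetic acid anti to the quaternary carbon in the conformer with H-8 next to the aryl plane (Felkin-type, acetate syn to methyl, regenerating the catalyst); the closest known reaction types are acid-promoted cation–olefin couplings of quinone monoketals with propenylbenzenes ([3+2]/[5+2] and anodic megaphone-type 8–1′ coupling), their enantioselective versions on chelated 2-alkoxyquinones, and counter-anion-directed asymmetric additions of styrenes to oxocarbenium ions (Prins type).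

**Step 3**
Reactants: 6 (1S,2R)-1-(3,4-dimethoxyphenyl)-2-[(1R)-3-methoxy-4-oxo-1-(prop-2-en-1-yl)cyclohexa-2,5-dien-1-yl]propyl acetate
Product: 8 (2S,3R,3aR,7aS)-2-(3,4-dimethoxyphenyl)-5-methoxy-3-methyl-3a-(prop-2-en-1-yl)-3,3a,7,7a-tetrahydro-1-benzofuran-6(2H)-one, via hydroxy dienone 7 (not isolated)
Conditions: K2CO3 (20 mol %), MeOH, 0 °C to rt
Reagents that add atoms: none
Why: Zemplén-type transesterification frees the benzylic alkoxide of 7, which adds 5-exo-trig (intramolecular oxa-Michael addition) to the β-carbon of the unsubstituted enone arm, the α-methoxy enone arm being deactivated; the short tether enforces a cis ring fusion, so C7a (S, H cis to allyl) is set by C3a while C2, C3 and C3a are untouched.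

**Compound list**
1 | eugenol, 4-allyl-2-methoxyphenol | C=CCc1ccc(O)c(OC)c1 | starting material
2 | rac-6-acetoxy-4-allyl-6-methoxycyclohexa-2,4-dien-1-one (racemic) | C=CCC1=CC(OC)(OC(C)=O)C(=O)C=C1 | intermediate
3 | (E)-methylisoeugenol, (E)-1,2-dimethoxy-4-(prop-1-en-1-yl)benzene | C/C=C/c1ccc(OC)c(OC)c1 | starting material
4 | 4-allyl-2-methoxyphenoxonium ion (drawn as its O-methyl oxocarbenium form; ion-paired with the IDPi anion) | C=CCC1=CC(=[O+]C)C(=O)C=C1 | intermediate
5 | benzylic cation, 1-(3,4-dimethoxyphenyl)-2-[3-methoxy-4-oxo-1-(prop-2-en-1-yl)cyclohexa-2,5-dien-1-yl]propan-1-ylium, both stereocentres arranged as in 6 | C=CC[C@]1(C=C(OC)C(=O)C=C1)[C@@H](C)[CH+]c1ccc(OC)c(OC)c1 | intermediate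
6 | (1S,2R)-1-(3,4-dimethoxyphenyl)-2-[(1R)-3-methoxy-4-oxo-1-(prop-2-en-1-yl)cyclohexa-2,5-dien-1-yl]propyl acetate | C=CC[C@]1(C=C(OC)C(=O)C=C1)[C@@H](C)[C@H](OC(C)=O)c1ccc(OC)c(OC)c1 | intermediate
7 | (4R)-4-[(1S,2R)-1-(3,4-dimethoxyphenyl)-1-hydroxypropan-2-yl]-2-methoxy-4-(prop-2-en-1-yl)cyclohexa-2,5-dien-1-one | C=CC[C@]1(C=C(OC)C(=O)C=C1)[C@@H](C)[C@H](O)c1ccc(OC)c(OC)c1 | intermediate
8 | (2S,3R,3aR,7aS)-2-(3,4-dimethoxyphenyl)-5-methoxy-3-methyl-3a-(prop-2-en-1-yl)-3,3a,7,7a-tetrahydro-1-benzofuran-6(2H)-one | C=CC[C@@]12C=C(OC)C(=O)C[C@@H]1O[C@H](c1ccc(OC)c(OC)c1)[C@@H]2C | target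

Total step count: 3. Longest linear sequence: 3 (from 1).

**Steps most likely to fail**

Step 2 (highest risk). Several things can go wrong here:
- attack at the free ortho carbon, giving the 8–5′ dihydrobenzofuran;
- poor C3/C3a diastereoselectivity, since the two dienone arms differ only by a remote methoxy group;
- low enantioselectivity;
- elimination of cation 5, or its interception by the allyl group.

The fallback sets out from 2 and comes back at 7. It replaces the styrene by an enamine and brings the aryl group in afterwards. Compound 2 is ionised in the presence of propanal and a chiral imidazolidinone·CF3CO2H salt (SN1-type aminocatalytic α-alkylation of an aldehyde with a stabilised cation; the enamine face sets the methyl-bearing carbon). After separation of diastereomers this gives (2R)-2-[(1S)-3-methoxy-4-oxo-1-(prop-2-en-1-yl)cyclohexa-2,5-dien-1-yl]propanal F2. 3,4-Dimethoxyphenyltitanium triisopropoxide, ArTi(OiPr)3 (from 4-bromo-1,2-dimethoxybenzene via ArMgBr and ClTi(OiPr)3; THF, −40 °C), then adds to the aldehyde only, anti to the quaternary carbon (Felkin–Anh). This gives 7, which the K2CO3/MeOH of step 3 closes to 8.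

Step 1. Compound 2 is a reactive 2,4-dienone that may dimerise by Diels–Alder reaction, and eugenol may instead lose a benzylic proton to a quinone methide. Para-acetoxylation is harmless, since that isomer ionises to the same ion 4. The fallback sets out from 1 and comes back at 6. Compound 1 is oxidised with PhI(OAc)2 in methanol at 0 °C to the quinone monoketal 4-allyl-6,6-dimethoxycyclohexa-2,4-dien-1-one F1, kept in solution. F1 is submitted to the step 2 conditions with acetic acid (2 equiv) and 5 Å molecular sieves. Loss of methanol gives the same ion 4, and external acetic acid now terminates cation 5 to give 6.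

Step 3. Methoxide may add to the dienone, cleavage of the hindered benzylic acetate may be slow, and the C2 ratio depends on the acetate capture in step 2. The fallback sets out from 6 and comes back at 7. It breaks the alkyl–oxygen bond instead of the acyl–oxygen bond: SN1 hydrolysis in 1,1,1,3,3,3-hexafluoropropan-2-ol/water (4:1, rt) re-forms cation 5 and captures it with water under the same Felkin-type control. The resulting 7 is closed to 8 in a separate operation with catalytic DBU in CH2Cl2. This fallback makes no compound outside the list (none F0).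

**Further compounds**
F1 | step 1 | 4-allyl-6,6-dimethoxycyclohexa-2,4-dien-1-one | C=CCC1=CC(OC)(OC)C(=O)C=C1
F2 | step 2 | (2R)-2-[(1S)-3-methoxy-4-oxo-1-(prop-2-en-1-yl)cyclohexa-2,5-dien-1-yl]propanal | C=CC[C@]1(C=C(OC)C(=O)C=C1)[C@@H](C)C=O
F0 | step 3 | none | none
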